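**Retrosynthetic overview**
1. Bromophycolide F ⇐ pivalate removal ⇐ Shi epoxidation of the 10',11'-olefin of macrolactone 14 (oxirane ring formed last).
2. 14 ⇐ Shiina macrolactonisation of seco acid 12 at the C14' carbinol (macrolactone ring formed second); C14'–OH ⇐ CBS reduction of ketone 10.
3. 10 ⇐ C12'–C13' bond by alkylating the dianion of 3-hydroxy-3-methylbutan-2-one with allylic bromide 7.
4. 7 ⇐ catalytic enantioselective bromonium-initiated cyclisation of achiral triene 6 (cyclohexane ring formed first; C2', C6', C7' set together).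
5. 6 ⇐ allyl 4-hydroxybenzoate + (2E,6E)-farnesyl bromide by ortho C-alkylation, then pivaloylation, SeO2 oxidation and Appel bromination.

Assumption: primed locants C1'–C15' count the terpenoid chain from the benzylic carbon (C1') to the carbinol carbon bearing the two methyls (C15'); the target is then (2'R,6'S,7'S,10'S,11'S,14'S). The chiral catalysts are bought or made separately and are not counted as steps.

**Route**

Step 1
Reactants: 1 allyl 4-hydroxybenzoate; 2 (2E,6E)-farnesyl bromide
Product: 3 allyl 4-hydroxy-3-[(2E,6E)-3,7,11-trimethyldodeca-2,6,10-trien-1-yl]benzoate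
Conditions: NaH (1.05 equiv), 1 (2 equiv), toluene, 0 °C to rt; then 2, rt, 24 h
Reagents that add atoms: none
Why: In non-polar toluene the tight sodium phenoxide ion pair is alkylated at the ortho carbon by SN2 attack on the primary allylic bromide (phenoxide ortho C-alkylation), which keeps the E,E geometry; the O-alkylated and bis-alkylated by-products are removed by chromatography.

Step 2
Reactants: 3 allyl 4-hydroxy-3-[(2E,6E)-farnesyl]benzoate
Product: 4 allyl 4-(pivaloyloxy)-3-[(2E,6E)-3,7,11-trimethyldodeca-2,6,10-trien-1-yl]benzoate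
Conditions: PivCl, Et3N, DMAP (cat.), CH2Cl2, 0 °C
Reagents that add atoms: pivaloyl chloride, CC(C)(C)C(=O)Cl
Why: DMAP-catalysed O-acylation makes the phenol oxygen non-nucleophilic, so it cannot trap the C3' cation as a chroman in step 5, and it keeps the phenol masked during lactonisation and epoxidation.

Step 3
Reactants: 4 the pivalate-protected farnesyl arene
Product: 5 allyl 3-[(2E,6E,10E)-12-hydroxy-3,7,11-trimethyldodeca-2,6,10-trien-1-yl]-4-(pivaloyloxy)benzoate
Conditions: SeO2 (0.3 equiv), t-BuOOH (3 equiv), salicylic acid (0.1 equiv), CH2Cl2, 0 °C to rt, stopped at about 70% conversion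
Reagents that add atoms: tert-butyl hydroperoxide, CC(C)(C)OO (the oxygen is relayed through SeO2, O=[Se]=O)
Why: The Sharpless SeO2/t-BuOOH allylic oxidation (ene reaction then [2,3]-sigmatropic shift) prefers the E-methyl of the terminal gem-dimethyl olefin over the internal olefins and gives the E allylic alcohol.

Step 4
Reactants: 5 the 12'-allylic alcohol
Product: 6 allyl 3-[(2E,6E,10E)-12-bromo-3,7,11-trimethyldodeca-2,6,10-trien-1-yl]-4-(pivaloyloxy)benzoate
Conditions: CBr4 (1.3 equiv), PPh3 (1.25 equiv), CH2Cl2, −20 °C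
Reagents that add atoms: carbon tetrabromide, BrC(Br)(Br)Br
Why: The Appel reaction converts the primary allylic alcohol to the bromide by SN2 without allylic transposition; the allylic C–Br then serves both as an inductive deactivator of the 10',11'-olefin in step 5 and as the electrophile in step 6.

Step 5
Reactants: 6 the achiral 12'-bromo triene
Product: 7 allyl 3-{[(1R,2S,3S)-3-bromo-2-[(3E)-5-bromo-4-methylpent-3-en-1-yl]-2-methyl-6-methylidenecyclohexyl]methyl}-4-(pivaloyloxy)benzoate
Conditions: (R)-3,3'-bis(2,4,6-triisopropylphenyl)-1,1'-binaphthyl-2,2'-diyl N-triflylthiophosphoramide (10 mol%; the antipode is used if the sense of induction proves opposite), DBDMH (1.05 equiv), toluene/CH2Cl2 4:1, −78 °C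
Reagents that add atoms: 1,3-dibromo-5,5-dimethylhydantoin (DBDMH), CC1(C)N(Br)C(=O)N(Br)C1=O
Why: Proposed new method: the chiral thiophosphoramide Lewis base takes Br+ from DBDMH (P=S→Br+ with the hydantoinate hydrogen-bonded to the N–H) and hands it to the Si face at C6' of the 6',7'-olefin, which is the only olefin whose bromonium ion can be captured through a six-membered chair by a 1,5-related π-bond (the 10',11'-olefin is deactivated roughly a hundredfold by its allylic C–Br and a 2',3'-bromonium ion is a dead end that gives Br+ back), so anti addition through the chair from the E,E-diene sets C6'(S), C7'(S) and C2'(R) together with Br, the C8' chain and the arylmethyl group all equatorial, and the ion-paired hindered hydantoinate removes a proton from the exposed C3' methyl of the tertiary cation to leave the exocyclic methylene; the closest known reaction is the chiral thiophosphoramide/DBDMH enantioselective bromo-polyene cyclisation of homogeranyl arenes and geranyl phenols, which starts at a terminal prenyl-type olefin and ends by arene or phenol capture, not at an internal olefin with proton loss.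

Step 6
Reactants: 7 the bromocyclohexane allylic bromide; 8 3-hydroxy-3-methylbutan-2-one
Product: 10 allyl 3-{[(1R,2S,3S)-3-bromo-2-[(3E)-8-hydroxy-4,8-dimethyl-7-oxonon-3-en-1-yl]-2-methyl-6-methylidenecyclohexyl]methyl}-4-(pivaloyloxy)benzoate, via dilithium dianion 9 (not isolated)
Conditions: 8 (3 equiv), LiN(iPr)2 (6.2 equiv), THF, −78 to 0 °C; then 7, DMPU, −78 to −40 °C; H2O quench
Reagents that add atoms: none
Why: The alkoxide–enolate dianion can only enolise toward the methyl group and is C-alkylated by SN2 at the primary allylic bromide (enolate alkylation, E geometry kept), while the equatorial neopentyl-type ring bromide has no anti-periplanar hydrogen for E2 and the hindered pivalate and the benzoate are not attacked at these temperatures.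

Step 7
Reactants: 10 the α-hydroxy ketone
Product: 11 allyl 3-{[(1R,2S,3S)-3-bromo-2-[(3E,7S)-7,8-dihydroxy-4,8-dimethylnon-3-en-1-yl]-2-methyl-6-methylidenecyclohexyl]methyl}-4-(pivaloyloxy)benzoate
Conditions: (R)-2-methyl-CBS-oxazaborolidine [(R)-1-methyl-3,3-diphenyl-tetrahydro-1H,3H-pyrrolo[1,2-c][1,3,2]oxazaborole] (20 mol%), catecholborane (3 equiv), toluene, −78 to −40 °C; then MeOH, aq. NaHCO3
Reagents that add atoms: none
Why: In the CBS reduction the (R)-oxazaborolidine binds the ketone anti to the bulky C15' side (the tertiary hydroxyl is first capped as its catecholborate) and delivers hydride to the face that gives the 14'S carbinol, and catecholborane does not hydroborate the olefins at this temperature.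

Step 8
Reactants: 11 the diol allyl ester
Product: 12 3-{[(1R,2S,3S)-3-bromo-2-[(3E,7S)-7,8-dihydroxy-4,8-dimethylnon-3-en-1-yl]-2-methyl-6-methylidenecyclohexyl]methyl}-4-(pivaloyloxy)benzoic acid
Conditions: Pd(PPh3)4 (5 mol%), N-methylaniline (3 equiv), THF, rt
Reagents that add atoms: none
Why: Zerovalent palladium ionises only the allyl ester (Tsuji–Trost deallylation) and the amine traps the π-allyl fragment under neutral conditions that leave the pivalate, the hindered alkyl bromide and the olefins untouched.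

Step 9
Reactants: 12 the seco acid
Product: 14 O-pivaloyl-10',11'-deoxybromophycolide F (the 15-membered macrolactone with a 10'E olefin), via mixed anhydride 13 (not isolated)
Conditions: 2-methyl-6-nitrobenzoic anhydride (MNBA, 1.3 equiv), DMAP (3 equiv), CH2Cl2, rt, syringe-pump addition of 12 to 1 mM final concentration
Reagents that add atoms: none
Why: In the Shiina macrolactonisation the mixed anhydride is acylated through the acyl-pyridinium by the secondary C14' hydroxyl, with the tertiary C15' hydroxyl too hindered to compete, and closely related diol acids of this family close to the same 15-membered ring.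

Step 10
Reactants: 14 the olefinic macrolactone
Product: 15 bromophycolide F O-pivalate
Conditions: ent-Shi ketone (1,2:4,5-di-O-isopropylidene-β-L-erythro-2,3-hexodiulo-2,6-pyranose, 0.3 equiv), KHSO5 (as 2KHSO5·KHSO4·K2SO4, 1.4 equiv), K2CO3, Bu4NHSO4 (cat.), MeCN/CH2(OMe)2/aq. Na2B4O7 buffer, 0 °C; Na2S2O3 quench
Reagents that add atoms: potassium peroxymonosulfate, [K+].[O-]S(=O)(=O)OO (oxygen relayed through the dioxirane of the ketone catalyst)
Why: In the Shi epoxidation the chiral dioxirane attacks the E-trisubstituted 10',11'-olefin through the spiro transition state on the face that gives the 10'S,11'S oxirane (the L-series ketone gives the mirror image of the R,R sense of the D-fructose catalyst), and the trisubstituted olefin reacts faster than the hindered 1,1-disubstituted exocyclic one.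

Step 11
Reactants: 15 bromophycolide F O-pivalate
Product: 16 bromophycolide F
Conditions: K2CO3 (1.5 equiv), MeOH, 0 °C
Reagents that add atoms: none
Why: Methanolysis cleaves the activated aryl pivalate much faster than the hindered alkyl benzoate lactone, which is further deactivated once the para-phenoxide forms, and the oxirane and the equatorial bromide are stable to cold carbonate.

**Compound list**
1 | allyl 4-hydroxybenzoate | C=CCOC(=O)c1ccc(O)cc1 | starting material
2 | (2E,6E)-farnesyl bromide, (2E,6E)-1-bromo-3,7,11-trimethyldodeca-2,6,10-triene | BrC/C=C(\C)CC/C=C(\C)CCC=C(C)C | starting material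
3 | allyl 4-hydroxy-3-[(2E,6E)-3,7,11-trimethyldodeca-2,6,10-trien-1-yl]benzoate | C=CCOC(=O)c1ccc(O)c(C/C=C(\C)CC/C=C(\C)CCC=C(C)C)c1 | intermediate
4 | allyl 4-(pivaloyloxy)-3-[(2E,6E)-3,7,11-trimethyldodeca-2,6,10-trien-1-yl]benzoate | C=CCOC(=O)c1ccc(OC(=O)C(C)(C)C)c(C/C=C(\C)CC/C=C(\C)CCC=C(C)C)c1 | intermediate
5 | allyl 3-[(2E,6E,10E)-12-hydroxy-3,7,11-trimethyldodeca-2,6,10-trien-1-yl]-4-(pivaloyloxy)benzoate | C=CCOC(=O)c1ccc(OC(=O)C(C)(C)C)c(C/C=C(\C)CC/C=C(\C)CC/C=C(\C)CO)c1 | intermediate
6 | allyl 3-[(2E,6E,10E)-12-bromo-3,7,11-trimethyldodeca-2,6,10-trien-1-yl]-4-(pivaloyloxy)benzoate | C=CCOC(=O)c1ccc(OC(=O)C(C)(C)C)c(C/C=C(\C)CC/C=C(\C)CC/C=C(\C)CBr)c1 | intermediate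
7 | allyl 3-{[(1R,2S,3S)-3-bromo-2-[(3E)-5-bromo-4-methylpent-3-en-1-yl]-2-methyl-6-methylidenecyclohexyl]methyl}-4-(pivaloyloxy)benzoate (ring C1 = C2', C2 = C7', C3 = C6') | C=C1CC[C@H](Br)[C@@](C)(CC/C=C(\C)CBr)[C@@H]1Cc2cc(C(=O)OCC=C)ccc2OC(=O)C(C)(C)C | intermediate
8 | 3-hydroxy-3-methylbutan-2-one | CC(=O)C(C)(C)O | starting material
9 | dilithium 2-methyl-3-oxidobut-3-en-2-olate (enolate–alkoxide dianion of 8) | [Li+].[Li+].C=C([O-])C(C)(C)[O-] | intermediate
10 | allyl 3-{[(1R,2S,3S)-3-bromo-2-[(3E)-8-hydroxy-4,8-dimethyl-7-oxonon-3-en-1-yl]-2-methyl-6-methylidenecyclohexyl]methyl}-4-(pivaloyloxy)benzoate | C=C1CC[C@H](Br)[C@@](C)(CC/C=C(\C)CCC(=O)C(C)(C)O)[C@@H]1Cc2cc(C(=O)OCC=C)ccc2OC(=O)C(C)(C)C | intermediate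
11 | allyl 3-{[(1R,2S,3S)-3-bromo-2-[(3E,7S)-7,8-dihydroxy-4,8-dimethylnon-3-en-1-yl]-2-methyl-6-methylidenecyclohexyl]methyl}-4-(pivaloyloxy)benzoate | C=C1CC[C@H](Br)[C@@](C)(CC/C=C(\C)CC[C@@H](C(C)(C)O)O)[C@@H]1Cc2cc(C(=O)OCC=C)ccc2OC(=O)C(C)(C)C | intermediate
12 | 3-{[(1R,2S,3S)-3-bromo-2-[(3E,7S)-7,8-dihydroxy-4,8-dimethylnon-3-en-1-yl]-2-methyl-6-methylidenecyclohexyl]methyl}-4-(pivaloyloxy)benzoic acid | C=C1CC[C@H](Br)[C@@](C)(CC/C=C(\C)CC[C@@H](C(C)(C)O)O)[C@@H]1Cc2cc(C(=O)O)ccc2OC(=O)C(C)(C)C | intermediate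
13 | mixed anhydride of 12 with 2-methyl-6-nitrobenzoic acid | C=C1CC[C@H](Br)[C@@](C)(CC/C=C(\C)CC[C@@H](C(C)(C)O)O)[C@@H]1Cc2cc(C(=O)OC(=O)c3c(C)cccc3[N+](=O)[O-])ccc2OC(=O)C(C)(C)C | intermediate
14 | O-pivaloyl-10',11'-deoxybromophycolide F: 15-membered lactone from the benzoate carbonyl to O–C14'(S), arene C3 joined through C1'H2 to C2'(R) of the (2'R,6'S,7'S) bromocyclohexane, 10'E olefin, C15' tertiary alcohol, phenol as pivalate | C=C1CC[C@H](Br)[C@@]2(C)CC/C=C(\C)CC[C@@H](C(C)(C)O)OC(=O)c3ccc(OC(=O)C(C)(C)C)c(c3)C[C@H]12 | intermediate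
15 | bromophycolide F O-pivalate, the (10'S,11'S)-oxirane of 14 | C=C1CC[C@H](Br)[C@@]2(C)CC[C@@H]3O[C@@]3(C)CC[C@@H](C(C)(C)O)OC(=O)c3ccc(OC(=O)C(C)(C)C)c(c3)C[C@H]12 | intermediate
16 | bromophycolide F, (2'R,6'S,7'S,10'S,11'S,14'S) | C=C1CC[C@H](Br)[C@@]2(C)CC[C@@H]3O[C@@]3(C)CC[C@@H](C(C)(C)O)OC(=O)c3ccc(O)c(c3)C[C@H]12 | target

**Totals**
Total step count: 11. Longest linear sequence: 11 steps (one linear sequence from 1; 2 and 8 are commercial).

**Steps most likely to fail, with fallbacks**

Step 5 (the proposed new cyclisation; risks are enantioselectivity at an internal olefin, site selectivity, and endocyclic olefin isomers from the proton loss). The fallback uses known chemistry and sets out from 6: racemic bromonium-induced polyene cyclisation with Et2SBr·SbBrCl5 in MeNO2 at −25 °C gives 7 together with its mirror-image bromocycle F1. Endocyclic olefin isomers are removed on AgNO3-impregnated silica, and the two enantiomers are separated by preparative chiral-phase SFC. The route is rejoined at 7.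

Step 9 (closing a 15-membered ring onto a hindered secondary carbinol next to a tertiary one). The fallback activates the alcohol terminus instead of the acid and sets out from 11. Selective mesylation of the secondary hydroxyl (MsCl, Et3N, −20 °C) gives the 14'-mesylate F2. NaH in THF closes the tertiary alkoxide onto C14' with inversion to the (14'R)-dimethyloxirane allyl ester F3. Pd(PPh3)4/N-methylaniline frees the oxiranyl benzoic acid F4. Cs2CO3 in DMF at 70 °C and 2 mM lets the carboxylate open the oxirane at the less substituted C14' with a second inversion, which gives the 14'S ester and the free C15' hydroxyl directly. The route is rejoined at 14.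

Step 10 (face selectivity of a reagent-controlled epoxidation on a conformationally restricted macrocyclic olefin, and competition from the exocyclic olefin). The fallback epoxidises before ring closure and sets out from 10, where the trisubstituted olefin is open-chain and no γ-hydroxyl is yet present. The same ent-Shi conditions give the (10'S,11'S)-epoxy ketone F5. (R)-CBS/catecholborane reduction gives the epoxy diol F6. Neutral deallylation gives the epoxy diol acid F7. Shiina lactonisation through its mixed anhydride F8, kept basic throughout to avoid tetrahydrofuran formation from the γ-hydroxy oxirane, gives the epoxy macrolactone pivalate. The route is rejoined at 15.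

**Further compounds**
F1 | step 5 | allyl 3-{[(1S,2R,3R)-3-bromo-2-[(3E)-5-bromo-4-methylpent-3-en-1-yl]-2-methyl-6-methylidenecyclohexyl]methyl}-4-(pivaloyloxy)benzoate (enantiomer of 7) | C=C1CC[C@@H](Br)[C@](C)(CC/C=C(\C)CBr)[C@H]1Cc2cc(C(=O)OCC=C)ccc2OC(=O)C(C)(C)C
F2 | step 9 | 14'-O-methanesulfonate of 11 | C=C1CC[C@H](Br)[C@@](C)(CC/C=C(\C)CC[C@@H](C(C)(C)O)OS(C)(=O)=O)[C@@H]1Cc2cc(C(=O)OCC=C)ccc2OC(=O)C(C)(C)C
F3 | step 9 | allyl 3-{[(1R,2S,3S)-3-bromo-2-[(3E)-6-[(2R)-3,3-dimethyloxiran-2-yl]-4-methylhex-3-en-1-yl]-2-methyl-6-methylidenecyclohexyl]methyl}-4-(pivaloyloxy)benzoate | C=C1CC[C@H](Br)[C@@](C)(CC/C=C(\C)CC[C@H]3OC3(C)C)[C@@H]1Cc2cc(C(=O)OCC=C)ccc2OC(=O)C(C)(C)C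
F4 | step 9 | benzoic acid corresponding to F3 | C=C1CC[C@H](Br)[C@@](C)(CC/C=C(\C)CC[C@H]3OC3(C)C)[C@@H]1Cc2cc(C(=O)O)ccc2OC(=O)C(C)(C)C
F5 | step 10 | (10'S,11'S)-oxirane of ketone 10 | C=C1CC[C@H](Br)[C@@](C)(CC[C@@H]3O[C@@]3(C)CCC(=O)C(C)(C)O)[C@@H]1Cc2cc(C(=O)OCC=C)ccc2OC(=O)C(C)(C)C
F6 | step 10 | (10'S,11'S)-oxirane of diol 11 | C=C1CC[C@H](Br)[C@@](C)(CC[C@@H]3O[C@@]3(C)CC[C@@H](C(C)(C)O)O)[C@@H]1Cc2cc(C(=O)OCC=C)ccc2OC(=O)C(C)(C)C
F7 | step 10 | (10'S,11'S)-oxirane of seco acid 12 | C=C1CC[C@H](Br)[C@@](C)(CC[C@@H]3O[C@@]3(C)CC[C@@H](C(C)(C)O)O)[C@@H]1Cc2cc(C(=O)O)ccc2OC(=O)C(C)(C)C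
F8 | step 10 | mixed anhydride of F7 with 2-methyl-6-nitrobenzoic acid | C=C1CC[C@H](Br)[C@@](C)(CC[C@@H]3O[C@@]3(C)CC[C@@H](C(C)(C)O)O)[C@@H]1Cc2cc(C(=O)OC(=O)c4c(C)cccc4[N+](=O)[O-])ccc2OC(=O)C(C)(C)C
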